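The 1,2-dioxane ring is opened at C4–C5 and O2–C3. Atoms C3, C4 and the whole methyl propanoate branch then come from methyl tiglate, used through its silyl dienolate as a γ-nucleophile and β-electrophile; O1, O2, C6 and C5 come from an α-silylperoxy aldehyde made from geranylgeraniol by asymmetric epoxidation, epoxide perhydrolysis and glycol cleavage. In one flask a vinylogous Mukaiyama aldol joins C4 to C5 and fluoride then frees the peroxide anion, which closes the ring by 6-exo conjugate addition at C3. The step exploits the 1,4 relationship between peroxide oxygen O2 and C5 across quaternary C6 of the dioxane. The aldol hydroxyl left on C5 is removed by radical deoxygenation.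

Key step: step 6

Remark on numbering: the dioxane is numbered O1, O2, C3 (bearing the propanoate), C4, C5, C6 (bearing methyl and the trienyl chain); C2' is the ester α-carbon.

Assumption: perhydrolysis of the 2,3-epoxy alcohol is taken to occur at the tertiary carbon with inversion, as is usual for acid-type opening of trisubstituted epoxides by H2O2.

Stereochemical limit of the route: C6 is set with reagent control in steps 1 and 2. C3 and C2' are both formed in step 6, C3 without useful control, so the target is one of several diastereomers and is isolated by preparative HPLC after step 8.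

Step 1
Reactants: 1 (2E,6E,10E)-geranylgeraniol
Product: 2 [(2S,3S)-3-methyl-3-[(3E,7E)-4,8,12-trimethyltrideca-3,7,11-trien-1-yl]oxiran-2-yl]methanol
Conditions: Ti(OiPr)4 (10 mol %), L-(+)-diethyl tartrate (12 mol %), t-BuOOH, 4 Å sieves, CH2Cl2, −20 °C
Reagents that add atoms: tert-butyl hydroperoxide, CC(C)(C)OO
Why: Sharpless asymmetric epoxidation touches only the allylic alcohol alkene, and the L-(+)-tartrate ligand delivers oxygen to the face that should give the (2S,3S)-epoxide, which fixes the future C6 centre.

Step 2
Reactants: 2 (2S,3S)-epoxy alcohol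
Product: 3 (2S,3R,6E,10E)-3-hydroperoxy-3,7,11,15-tetramethylhexadeca-6,10,14-triene-1,2-diol
Conditions: anhydrous H2O2 in Et2O (10 equiv), H3PMo12O40 (3 mol %), 0 °C to rt
Reagents that add atoms: hydrogen peroxide, OO
Why: Acid-type epoxide perhydrolysis, in which the activated oxirane is opened by H2O2 at the tertiary carbon in an SN2-like manner, should invert C3 to the (3R)-hydroperoxide and leave C2 untouched.

Step 3
Reactants: 3 hydroperoxy diol
Product: 4 (2R,5E,9E)-2-hydroperoxy-2,6,10,14-tetramethylpentadeca-5,9,13-trienal
Conditions: NaIO4 (1.2 equiv), THF/pH 7 buffer, 0 °C; crude product kept cold and used at once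
Reagents that add atoms: none
Why: Periodate glycol cleavage removes C1 as formaldehyde and turns C2 into the aldehyde carbon (the future C5); the quaternary peroxide carbon has no α-hydrogen and cannot epimerise.

Step 4
Reactants: 4 α-hydroperoxy aldehyde
Product: 5 (2R,5E,9E)-2,6,10,14-tetramethyl-2-[(triethylsilyl)peroxy]pentadeca-5,9,13-trienal
Conditions: Et3SiOTf (1.2 equiv), 2,6-lutidine (1.5 equiv), CH2Cl2, −78 °C
Reagents that add atoms: triethylsilyl trifluoromethanesulfonate, CC[Si](CC)(CC)OS(=O)(=O)C(F)(F)F
Why: O-silylation of the hydroperoxide masks the acidic O–O–H, which would quench the dienolate and lets the aldehyde fragment; no stereocentre is affected.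

Step 5
Reactants: 6 methyl tiglate
Product: 7 [(1-methoxy-2-methylbuta-1,3-dien-1-yl)oxy]trimethylsilane
Conditions: LiN(iPr)2, THF/DMPU, −78 °C; then Me3SiCl, −78 °C to rt
Reagents that add atoms: chlorotrimethylsilane, C[Si](C)(C)Cl
Why: Kinetic γ-deprotonation of the enoate and O-silylation of the lithium dienolate give the vinylketene silyl acetal; no stereocentre is formed and the ketene acetal geometry is of no consequence.

Step 6
Reactants: 5 α-silylperoxy aldehyde and 7 silyl dienolate
Product: 9 methyl (2R)-2-[(3S,6R)-5-hydroxy-6-methyl-6-[(3E,7E)-4,8,12-trimethyltrideca-3,7,11-trien-1-yl]-1,2-dioxan-3-yl]propanoate (both C5 epimers), via silylperoxy hydroxy enoate 8 (not isolated)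
Conditions: 7 (1.5 equiv), BF3·OEt2 (1.1 equiv), CH2Cl2/Et2O, −78 °C; then Bu4NF (3 equiv), CF3CH2OH/THF, −78 to 0 °C, same flask
Reagents that add atoms: none
Why: BF3 activates aldehyde 5 for a vinylogous Mukaiyama aldol addition in which the γ-carbon of dienolate 7 forms C4–C5 and leaves the (E)-enoate 8, and fluoride then cleaves the O–Si bond so that the peroxide anion adds to the β-carbon C3 (intramolecular peroxy-Michael addition) while CF3CH2OH protonates the ester enolate at C2' before it can attack the O–O bond. The closest known reaction types are the Lewis-acid vinylogous aldol of tiglate silyl dienolates with α-branched aldehydes and the base-induced cyclisation of hydroperoxy enoates to 1,2-dioxanes. The dioxane ring closes in the 6-exo-trig mode through a chair with the enoate equatorial. C5 is formed without control and is erased in step 8; C3 receives no useful bias from C6, whose methyl and CH2R groups are alike in size, so both C3 epimers are expected; C2' is set by enolate protonation under allylic strain (C3–H in the enolate plane), and anti addition across the (E)-enoate would give the required 2',3-syn (2'R,3S) pair, although the facial preference between ring oxygen and ring CH2 is not secure. The step needs γ- over α-attack, which the quaternary α-carbon of 5 and the α-methyl of 7 secure, and an intact O–O bond, which silylation and −78 °C secure; the (3S,2'R) isomer is separated after step 8.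

Step 7
Reactants: 9 5-hydroxy dioxane ester
Product: 10 methyl (2R)-2-[(3S,6R)-6-methyl-5-[(phenoxycarbonothioyl)oxy]-6-[(3E,7E)-4,8,12-trimethyltrideca-3,7,11-trien-1-yl]-1,2-dioxan-3-yl]propanoate (both C5 epimers)
Conditions: PhOC(S)Cl (2 equiv), pyridine, DMAP (cat.), CH2Cl2, 0 °C to rt
Reagents that add atoms: O-phenyl chlorothionoformate, S=C(Cl)Oc1ccccc1
Why: O-thioacylation of the secondary alcohol under amine conditions (first half of the Barton–McCombie deoxygenation) avoids a free alkoxide next to the peroxide; no stereocentre changes.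

Step 8
Reactants: 10 thionocarbonate
Product: 11 methyl (2R)-2-[(3S,6R)-6-methyl-6-[(3E,7E)-4,8,12-trimethyltrideca-3,7,11-trien-1-yl]-1,2-dioxan-3-yl]propanoate (target)
Conditions: Bu3SnH (1.5 equiv, slow addition), AIBN (0.2 equiv), toluene, 80 °C; then preparative HPLC
Reagents that add atoms: none
Why: Barton–McCombie radical deoxygenation should reduce the ring-bound C5 radical, which cannot reach the geometry for backside attack on the O–O bond, so both C5 epimers converge on the C5 methylene while C3, C6 and C2' stay untouched.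

Compound list
1 | (2E,6E,10E)-3,7,11,15-tetramethylhexadeca-2,6,10,14-tetraen-1-ol (geranylgeraniol) | OC/C=C(\C)CC/C=C(\C)CC/C=C(\C)CCC=C(C)C | starting material
2 | [(2S,3S)-3-methyl-3-[(3E,7E)-4,8,12-trimethyltrideca-3,7,11-trien-1-yl]oxiran-2-yl]methanol | OC[C@@H]1O[C@@]1(C)CC/C=C(\C)CC/C=C(\C)CCC=C(C)C | intermediate
3 | (2S,3R,6E,10E)-3-hydroperoxy-3,7,11,15-tetramethylhexadeca-6,10,14-triene-1,2-diol | OC[C@H](O)[C@](C)(OO)CC/C=C(\C)CC/C=C(\C)CCC=C(C)C | intermediate
4 | (2R,5E,9E)-2-hydroperoxy-2,6,10,14-tetramethylpentadeca-5,9,13-trienal | O=C[C@](C)(OO)CC/C=C(\C)CC/C=C(\C)CCC=C(C)C | intermediate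
5 | (2R,5E,9E)-2,6,10,14-tetramethyl-2-[(triethylsilyl)peroxy]pentadeca-5,9,13-trienal | O=C[C@](C)(OO[Si](CC)(CC)CC)CC/C=C(\C)CC/C=C(\C)CCC=C(C)C | intermediate
6 | methyl (E)-2-methylbut-2-enoate (methyl tiglate) | C/C=C(\C)C(=O)OC | starting material
7 | [(1-methoxy-2-methylbuta-1,3-dien-1-yl)oxy]trimethylsilane | COC(O[Si](C)(C)C)=C(C)C=C | intermediate
8 | methyl (2E,6R,9E,13E)-5-hydroxy-2,6,10,14,18-pentamethyl-6-[(triethylsilyl)peroxy]nonadeca-2,9,13,17-tetraenoate (C5 epimers; present as its O–BF2 aldolate until fluoride is added) | COC(=O)/C(C)=C/CC(O)[C@](C)(OO[Si](CC)(CC)CC)CC/C=C(\C)CC/C=C(\C)CCC=C(C)C | intermediate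
9 | methyl (2R)-2-[(3S,6R)-5-hydroxy-6-methyl-6-[(3E,7E)-4,8,12-trimethyltrideca-3,7,11-trien-1-yl]-1,2-dioxan-3-yl]propanoate (C5 epimers) | COC(=O)[C@H](C)[C@@H]1CC(O)[C@@](C)(CC/C=C(\C)CC/C=C(\C)CCC=C(C)C)OO1 | intermediate
10 | methyl (2R)-2-[(3S,6R)-6-methyl-5-[(phenoxycarbonothioyl)oxy]-6-[(3E,7E)-4,8,12-trimethyltrideca-3,7,11-trien-1-yl]-1,2-dioxan-3-yl]propanoate (C5 epimers) | COC(=O)[C@H](C)[C@@H]1CC(OC(=S)Oc2ccccc2)[C@@](C)(CC/C=C(\C)CC/C=C(\C)CCC=C(C)C)OO1 | intermediate
11 | methyl (2R)-2-[(3S,6R)-6-methyl-6-[(3E,7E)-4,8,12-trimethyltrideca-3,7,11-trien-1-yl]-1,2-dioxan-3-yl]propanoate | COC(=O)[C@H](C)[C@@H]1CC[C@@](C)(CC/C=C(\C)CC/C=C(\C)CCC=C(C)C)OO1 | target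

Total step count: 8. Longest linear sequence: 7 (steps 1, 2, 3, 4, 6, 7, 8).

Steps most likely to fail

Step 6. The dienolate may attack through its α-carbon, the Lewis acid may heterolyse the O–O bond, or the β-hydroxy peroxide may undergo retro-aldol or Grob-type cleavage once fluoride is added; lack of facial selectivity at C3 also lowers the share of the wanted diastereomer. The fallback sets out from 5 and forms C4–C5 without Lewis acid: allylboration with pinacol allylboronate (CH2Cl2, rt) should give the homoallylic alcohol (5R,8E,12E)-5,9,13,17-tetramethyl-5-[(triethylsilyl)peroxy]octadeca-1,8,12,16-tetraen-4-ol F1. Cross-metathesis of F1 with methyl methacrylate (second-generation Hoveyda–Grubbs catalyst, CH2Cl2, 40 °C) should then give the (E)-enoate 8, this time isolated. Its cyclisation with Bu4NF in CF3CH2OH/THF comes back to the route at 9.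

Step 8. The stannyl radical may attack the O–O bond, or the C5 radical may open the ring by β-fragmentation with loss of the peroxyl group. The fallback sets out from 9, so step 7 is skipped as well. Syn-dehydration with the Burgess reagent (benzene, 50 °C) can only run toward C4 and should give methyl (2R)-2-[(3S,6R)-6-methyl-6-[(3E,7E)-4,8,12-trimethyltrideca-3,7,11-trien-1-yl]-3,6-dihydro-1,2-dioxin-3-yl]propanoate F2. Diimide reduction of the ring alkene of F2 (dipotassium azodicarboxylate, AcOH, MeOH, 0 °C) spares the trisubstituted chain alkenes and the peroxide and comes back to the route at 11.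

Step 3. The free α-hydroperoxy aldehyde may fragment, through its cyclic peroxyhemiacetal, to the C18 methyl ketone and formic acid during cleavage and handling. The fallback sets out from 3 and reverses the order of events: the more acidic hydroperoxide is silylated selectively (Et3SiCl 1.05 equiv, Et3N, CH2Cl2, −78 °C) to (2S,3R,6E,10E)-3,7,11,15-tetramethyl-3-[(triethylsilyl)peroxy]hexadeca-6,10,14-triene-1,2-diol F3. Periodate cleavage of the glycol of F3 comes back to the route at 5, so that no free α-hydroperoxy aldehyde is formed.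

Further compounds
F1 | step 6 | (5R,8E,12E)-5,9,13,17-tetramethyl-5-[(triethylsilyl)peroxy]octadeca-1,8,12,16-tetraen-4-ol (C4 epimers) | C=CCC(O)[C@](C)(OO[Si](CC)(CC)CC)CC/C=C(\C)CC/C=C(\C)CCC=C(C)C
F2 | step 8 | methyl (2R)-2-[(3S,6R)-6-methyl-6-[(3E,7E)-4,8,12-trimethyltrideca-3,7,11-trien-1-yl]-3,6-dihydro-1,2-dioxin-3-yl]propanoate | COC(=O)[C@H](C)[C@@H]1C=C[C@@](C)(CC/C=C(\C)CC/C=C(\C)CCC=C(C)C)OO1
F3 | step 3 | (2S,3R,6E,10E)-3,7,11,15-tetramethyl-3-[(triethylsilyl)peroxy]hexadeca-6,10,14-triene-1,2-diol | OC[C@H](O)[C@](C)(OO[Si](CC)(CC)CC)CC/C=C(\C)CC/C=C(\C)CCC=C(C)C
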